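**Retrosynthetic overview**
1. Target 10 has one ring to make, the dihydropyran (ring B) fused to the monoformyl phloroglucinol ring (ring A); both benzene rings are bought.
2. Ring B is opened across O1–C2 and C3–C4 at once (retro oxa-Diels–Alder), the union thought to operate in the biogenesis of the sideroxylonal family: ortho-quinone methide 9 (ring A unit) plus (E)-styrene 8 (diformyl unit).
3. Both partners carry every phenol and aldehyde free; one chiral phosphoric acid sets C2, C3 and C4 in that single step.
4. 9 ⇐ benzylic alcohol 3 ⇐ 2,4,6-trihydroxybenzaldehyde 1 + 3-methylbutanal 2; 8 ⇐ triformylphloroglucinol 4 (bulk framework monomer) + isobutylmagnesium chloride 5, via 6 and 7.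
5. Order of ring formation: ring B only, in the last step.

Assumption: the sense of induction of the (R)-configured phosphoric acid in step 3 is taken by analogy and must be checked on the first run; if it gives the antipode, the (S)-acid is used with nothing else changed.

Step 1
Reactants: 1 2,4,6-trihydroxybenzaldehyde; 2 3-methylbutanal
Product: 3 rac-2,4,6-trihydroxy-3-(1-hydroxy-3-methylbutyl)benzaldehyde
Conditions: t-BuMgCl (3.0 equiv), THF/PhMe, 0 °C; then 2 (1.0 equiv), 0 °C → rt; sat. aq. NH4Cl, 0 °C; crude product used at once
Reagents that add atoms: 3-methylbutanal (2), CC(C)CC=O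
Why: Casiraghi-type ortho-hydroxyalkylation, in which the magnesium phenoxide form of 1 delivers the magnesium-bound aldehyde to the ring carbon between two oxygens and the adduct stays locked as a magnesium chelate until the cold buffered quench, which keeps it from losing water or reacting a second time; the carbinol centre is formed racemic on purpose because step 3 erases it.

Step 2
Reactants: 4 2,4,6-trihydroxybenzene-1,3,5-tricarbaldehyde; 5 isobutylmagnesium chloride
Product: 8 2,4,6-trihydroxy-5-[(E)-3-methylbut-1-en-1-yl]benzene-1,3-dicarbaldehyde, via benzylic alcohol 6 (not isolated), via quinone methide 7 (not isolated)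
Conditions: 5 (4.2 equiv), THF, −20 → 0 °C; 1 M HCl, 0 °C, extract; crude 6, pyridinium p-toluenesulfonate (5 mol%), 4 Å molecular sieves, PhMe (0.01 M), 80 °C
Reagents that add atoms: isobutylmagnesium chloride (5), CC(C)C[Mg]Cl
Why: Grignard addition to an ortho-hydroxybenzaldehyde with excess reagent (three equivalents go to the phenols, the fourth adds to one formyl group, and the resulting tetra-anion resists a second addition), then acid-catalysed dehydration of 6 to quinone methide 7, which at high dilution tautomerises by 1,5-hydrogen shift to the aromatic styrene faster than it can dimerise; the (E)-alkene is the thermodynamic geometry of a 2,6-disubstituted styrene.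

Step 3
Reactants: 3 rac-2,4,6-trihydroxy-3-(1-hydroxy-3-methylbutyl)benzaldehyde; 8 2,4,6-trihydroxy-5-[(E)-3-methylbut-1-en-1-yl]benzene-1,3-dicarbaldehyde
Product: 10 (2R,3R,4S)-2-(3,5-diformyl-2,4,6-trihydroxyphenyl)-5,7-dihydroxy-4-(2-methylpropyl)-3-(propan-2-yl)-3,4-dihydro-2H-chromene-6-carbaldehyde, via quinone methide 9 (not isolated)
Conditions: (R)-3,3'-bis(2,4,6-triisopropylphenyl)-1,1'-binaphthyl-2,2'-diyl hydrogen phosphate (10 mol%), 5 Å molecular sieves, PhMe/CH2Cl2 1:1, −20 °C; 3 added by syringe pump over 12 h to 8 (2.5 equiv); excess 8 recovered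
Reagents that add atoms: none
Why: Proposed new method: the phosphoric acid ionises 3 to the (E)-quinone methide 9 (water goes to the sieves) and holds it by hydrogen bonding at its unhindered carbonyl oxygen (the one para to the formyl group, next to the ring C–H) while its P=O holds an ortho-hydroxyl of 8, so that the styrene β-carbon adds to one face of the methide carbon and that same oxygen closes onto the benzylic carbon of 8 in an asynchronous inverse-electron-demand oxa-Diels–Alder reaction that copies the presumed biogenetic union; the twisted 2,6-dioxygenated aryl group of 8 lies exo and the isopropyl group endo (3,4-cis, as in the natural series), the (E)-alkene gives 2,3-trans (C2 is also the centre that equilibrates to trans under acid), the catalyst's choice of methide face sets 4S and thereby 3R and 2R, and slow addition of 3 to excess 8 keeps 9 from reacting with itself; the closest known reaction type is the chiral phosphoric acid-catalysed enantioselective oxa-Diels–Alder reaction of ortho-quinone methides, made in the flask from ortho-hydroxybenzylic alcohols, with ortho-hydroxystyrenes, which has not been run with an alkyl-substituted methide on a free polyphenol.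

**Compound list**
1 | 2,4,6-trihydroxybenzaldehyde | O=Cc1c(O)cc(O)cc1O | starting material
2 | 3-methylbutanal | CC(C)CC=O | starting material
3 | rac-2,4,6-trihydroxy-3-(1-hydroxy-3-methylbutyl)benzaldehyde | CC(C)CC(O)c1c(O)cc(O)c(C=O)c1O | intermediate
4 | 2,4,6-trihydroxybenzene-1,3,5-tricarbaldehyde | O=Cc1c(O)c(C=O)c(O)c(C=O)c1O | starting material
5 | isobutylmagnesium chloride | CC(C)C[Mg]Cl | starting material
6 | rac-2,4,6-trihydroxy-5-(1-hydroxy-3-methylbutyl)benzene-1,3-dicarbaldehyde | CC(C)CC(O)c1c(O)c(C=O)c(O)c(C=O)c1O | intermediate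
7 | 2,4-dihydroxy-5-[(E)-3-methylbutylidene]-6-oxocyclohexa-1,3-diene-1,3-dicarbaldehyde | CC(C)C/C=C1/C(=O)C(C=O)=C(O)C(C=O)=C1O | intermediate
8 | 2,4,6-trihydroxy-5-[(E)-3-methylbut-1-en-1-yl]benzene-1,3-dicarbaldehyde | CC(C)/C=C/c1c(O)c(C=O)c(O)c(C=O)c1O | intermediate
9 | 2,6-dihydroxy-3-[(E)-3-methylbutylidene]-4-oxocyclohexa-1,5-diene-1-carbaldehyde | CC(C)C/C=C1/C(=O)C=C(O)C(C=O)=C1O | intermediate
10 | (2R,3R,4S)-2-(3,5-diformyl-2,4,6-trihydroxyphenyl)-5,7-dihydroxy-4-(2-methylpropyl)-3-(propan-2-yl)-3,4-dihydro-2H-chromene-6-carbaldehyde | CC(C)C[C@@H]1c2c(cc(O)c(C=O)c2O)O[C@@H](c2c(O)c(C=O)c(O)c(C=O)c2O)[C@@H]1C(C)C | target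

**Total step count:** 3. **Longest linear sequence:** 2 steps (1 → 3 → 10, or 4 → 8 → 10).

**Steps most likely to fail, and fallbacks**

Step 3 is the most likely to fail. Quinone methide 9 may react with itself, the ring may close through the other ortho oxygen to give the 8-formyl isomer, and the enantioselectivity on a substrate with this many hydrogen-bond donors is the least predictable point. The fallback gives up catalyst control and resolves instead. It sets out from 3 and 8, which are combined with an achiral acid (diphenyl phosphate 10 mol%, PhMe, 40 °C, sieves), relying only on the substrate-controlled exo-aryl cycloaddition, to give racemic (2R*,3R*,4S*)-2-(3,5-diformyl-2,4,6-trihydroxyphenyl)-5,7-dihydroxy-4-(2-methylpropyl)-3-(propan-2-yl)-3,4-dihydro-2H-chromene-6-carbaldehyde F1. Condensation with (S)-1-phenylethylamine (3.3 equiv, EtOH, rt) turns the three aldehydes into stable ortho-hydroxyaryl imines. This gives the tris-[(S)-1-phenylethyl]imine of 10 F2 and the tris-[(S)-1-phenylethyl]imine of the antipode of 10 F3, which are diastereomers and are separated by crystallisation or chromatography. F2 is hydrolysed (1 M HCl, THF, rt) and the route is rejoined at 10.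

Step 2 is next. The formyl groups of the triply deprotonated 4 may be too poor as electrophiles for clean mono-addition, and 7 may be caught by 8 (giving the homodimer) before it tautomerises. The fallback makes the alkene by carbonyl olefination, so that neither 6 nor 7 is ever formed. It sets out from 4: Wittig reaction of one formyl group with isobutylidenetriphenylphosphorane (from isobutyltriphenylphosphonium bromide and KN(SiMe3)2, 4.2 equiv, THF, −78 °C → rt; three equivalents are used up as base by the phenols) gives mainly the kinetic alkene 2,4,6-trihydroxy-5-[(Z)-3-methylbut-1-en-1-yl]benzene-1,3-dicarbaldehyde F4. I2 (5 mol%, CH2Cl2, daylight) then isomerises F4 to the far less strained (E)-alkene, and the route is rejoined at 8.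

Step 1 is third. Alcohol 3 may lose water during work-up and oligomerise, or 1 may be alkylated twice. The fallback traps the alcohol on boron as it forms. It sets out from 1 (with 2): phenylboronic acid-templated ortho-hydroxyalkylation (PhB(OH)2 1.1 equiv, 2 1.2 equiv, propionic acid cat., PhMe, reflux, water separator) gives the cyclic boronate rac-5,7-dihydroxy-4-(2-methylpropyl)-2-phenyl-4H-1,3,2-benzodioxaborinine-6-carbaldehyde F5. This is a storable form of 3 in which the benzylic oxygen is tied to boron and cannot leave. Propane-1,3-diol (THF, rt) removes the boron just before use, and the route is rejoined at 3.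

**Further compounds**
F1 | step 3 | racemic (2R*,3R*,4S*)-2-(3,5-diformyl-2,4,6-trihydroxyphenyl)-5,7-dihydroxy-4-(2-methylpropyl)-3-(propan-2-yl)-3,4-dihydro-2H-chromene-6-carbaldehyde | CC(C)C[C@@H]1c2c(cc(O)c(C=O)c2O)O[C@@H](c2c(O)c(C=O)c(O)c(C=O)c2O)[C@@H]1C(C)C.CC(C)C[C@H]1c2c(cc(O)c(C=O)c2O)O[C@H](c2c(O)c(C=O)c(O)c(C=O)c2O)[C@H]1C(C)C
F2 | step 3 | tris-[(S)-1-phenylethyl]imine of 10 | CC(C)C[C@@H]1c2c(cc(O)c(C=N[C@@H](C)c3ccccc3)c2O)O[C@@H](c2c(O)c(C=N[C@@H](C)c3ccccc3)c(O)c(C=N[C@@H](C)c3ccccc3)c2O)[C@@H]1C(C)C
F3 | step 3 | tris-[(S)-1-phenylethyl]imine of the antipode of 10 | CC(C)C[C@H]1c2c(cc(O)c(C=N[C@@H](C)c3ccccc3)c2O)O[C@H](c2c(O)c(C=N[C@@H](C)c3ccccc3)c(O)c(C=N[C@@H](C)c3ccccc3)c2O)[C@H]1C(C)C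
F4 | step 2 | 2,4,6-trihydroxy-5-[(Z)-3-methylbut-1-en-1-yl]benzene-1,3-dicarbaldehyde | CC(C)/C=C\c1c(O)c(C=O)c(O)c(C=O)c1O
F5 | step 1 | rac-5,7-dihydroxy-4-(2-methylpropyl)-2-phenyl-4H-1,3,2-benzodioxaborinine-6-carbaldehyde | CC(C)CC1OB(c2ccccc2)Oc2cc(O)c(C=O)c(O)c21
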